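## Analysis of the target

The target 15 is a ternaphthalene built from three 8-methoxynaphthalen-1-ol units. Unit A is joined through its C2 to C2 of the central unit B (ortho to both hydroxyls), and unit C through its C4 to C4 of unit B (para to both hydroxyls). Unit B therefore carries OH at C1, aryl groups at C2 and C4, H at C3 and OMe at C8, peri to the OH. There is no stereocentre. The 2,2′ axis has only two hydroxyls as ortho groups and the 4,4′ axis is of the 1,1′-binaphthyl type with peri hydrogens only, so both are expected to rotate at ambient temperature; the SMILES string carries no descriptor and no configuration has to be controlled. The sensitive groups are three electron-rich, hydrogen-bonded peri-methoxy naphthols: they are easily oxidised to naphthoquinones, they are nucleophilic at C2 and C4, and OH and OMe must stay distinguished in every unit, which excludes a late global demethylation. The difficulty is purely regiochemical: three copies of one monomer must be joined once ortho–ortho and once para–para, the central copy at both positions, although each copy offers C2 and C4 (and C5 and C7 of its anisole ring) with similar reactivity. The feature that invites a different cut is the phenol ring of unit B (C1, C2, C3, C4, C4a, C8a). Its ring-fusion carbons C8a and C4a are ortho and meta to the C8 methoxy group, the two positions at which 3-methoxybenzyne (12) takes up first a carbon nucleophile (meta) and then a carbonyl carbon (ortho). Its C1–O/C2–aryl edge, together with O1–C1=C2 of unit A, is the skeleton of a five-membered aryl lactone.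

## Retrosynthetic reasoning

**15 ⇒ 14.** The last operation only unmasks the hydroxyl of unit C. That hydroxyl is kept as an acetal because as a free naphtholate it would hinder the palladium step and offer a further nucleophile to the aryne. The acetal is removed by acid that does not touch the three methyl ethers.

**14 ⇒ 9 + 10 (key cut).** The bonds C4–C4a and C1–C8a of unit B are cut. This separates the anisole ring of unit B, which becomes aryne 12 made in the flask from 10, from a four-carbon chain C1–C2–C3–C4 that already carries unit A on C2 and unit C on C4. Both biaryl bonds of the target are then ordinary bonds from a chain carbon to one naphthalene, and no two arenes have to be coupled. C1 must be at the ester oxidation level and is tied to O1 of unit A as the lactone 9. The lactone protects that hydroxyl, activates the carbonyl and releases the naphthol of unit A in the ring-forming event. The forward reaction requires that dienolate 11 reacts through its γ-carbon with the aryne carbon remote from OMe and that the aryl anion next to OMe then closes onto the lactone carbonyl. The ortho link, the para link and the peri OMe/OH relation are then all fixed by the connectivity of 9 and the polarisation of 12. A chain carrying a second unsaturated ester, so that the ring of unit C would also come from an aryne, was considered and dropped: its dienolate would cyclise by intramolecular Michael addition.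

**9 ⇒ 6 + 8.** The bond between the γ-carbon of the chain (future C4 of unit B) and the bromine-bearing carbon of 8 is cut. It is made by palladium-catalysed arylation of the dienolate of 6, whose α-carbon is fully substituted, so the terminal carbon is the accessible site. Unit C enters as its para bromide, the one position of the monomer that simple electrophilic substitution reaches selectively.

**6 ⇒ 3 ⇒ 1 + 2.** The bond between C2 of unit A and the α-carbon of the chain is cut as a [3,3]-sigmatropic shift of the allyl aryl ether 3. That shift can only deliver the ortho isomer and places the ester carbon next to the hydroxyl, so lactonisation follows. The ether 3 comes from 1 and 2 by O-alkylation.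

**8 ⇒ 7 ⇒ 1.** Bromination is done on the free naphthol 1, where OH is the dominant donor and directs para within the phenol ring. Protection comes second, because after O-alkylation the two rings of the monomer would be activated to the same degree.

## Alternatives that were turned down

**Alternative 1:** the textbook cut through both biaryl bonds. Two site-selective Suzuki–Miyaura couplings would join 1-(benzyloxy)-2,4-dibromo-8-methoxynaphthalene A1 with the boronate 2-[1-(benzyloxy)-8-methoxynaphthalen-2-yl]-4,4,5,5-tetramethyl-1,3,2-dioxaborolane A2 and with [4-(benzyloxy)-5-methoxynaphthalen-1-yl]boronic acid A3. It was turned down for three reasons: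
- Three differently functionalised and protected monomers are needed, and the order of the two couplings on A1 rests on a small difference between a bromide flanked by an alkoxy group and one flanked by a peri hydrogen.
- Both couplings build hindered biaryls.
- The sequence runs to about ten steps with three protecting groups, and the regiochemistry is bought three separate times by halogenation or metalation.

**Alternative 2:** the biomimetic cut. Oxidative phenol coupling of 1 would give the 4,4′-dimer 4-(4-hydroxy-5-methoxynaphthalen-1-yl)-8-methoxynaphthalen-1-ol A4, followed by a second oxidative coupling of A4 with 1 at the ortho positions. It was turned down for three reasons: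
- The naphthoxyl radical of 1 carries spin at C2 and C4, so 2,2′-, 2,4′- and 4,4′-linked dimers and their trimers are all expected.
- The second coupling requires ortho attack on a monomer whose para position is the more accessible one.
- Every product is more easily oxidised than 1, which leads on to quinones.

Nothing in the substrate controls any of these points, so the brevity of the route would be paid for in separation.

**Alternative 3:** a temporary bridge across the 2,2′ bond. The oxygens of unit A and unit B would be tied in the silyl ether di-tert-butyl[(2-bromo-8-methoxynaphthalen-1-yl)oxy]{[8-methoxy-4-(5-methoxy-4-(methoxymethoxy)naphthalen-1-yl)naphthalen-1-yl]oxy}silane A5. Palladium-catalysed intramolecular C–H arylation would close the seven-membered dioxasilepine A6, and fluoride would remove the silicon. It was turned down for two reasons: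
- The bridge secures only the ortho–ortho bond. The 4,4′ bond inside A5 must still come from a cross-coupling of two para-functionalised monomers, and an ortho-brominated monomer is needed as well.
- The route is longer than Alternative 1, and it answers a selectivity question that the chosen cut does not pose.

Key step: step 6

Assumptions: 1, 2 and 10 are purchased. The alkene geometry of 6 and 9 is not controlled and need not be, because both compounds are used only through their dienolates.

## Route

Step 1
Reactants: 1 8-methoxynaphthalen-1-ol; 2 methyl (E)-4-bromobut-2-enoate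
Product: 3 methyl (E)-4-[(8-methoxynaphthalen-1-yl)oxy]but-2-enoate
Conditions: K2CO3, acetone, reflux
Reagents that add atoms: none
Why: Williamson ether synthesis: the potassium naphtholate displaces the primary allylic bromide of 2 by SN2, the E-alkene is untouched, and the mild carbonate base should not deconjugate the crotonate.

Step 2
Reactants: 3 methyl (E)-4-[(8-methoxynaphthalen-1-yl)oxy]but-2-enoate
Product: 6 (3E)-3-ethylidene-9-methoxynaphtho[1,2-b]furan-2(3H)-one, via hydroxy ester 4 (not isolated), via vinyl lactone 5 (not isolated)
Conditions: PhNEt2, 200 °C, MeOH distilled off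
Reagents that add atoms: none
Why: Aromatic Claisen rearrangement: the [3,3] shift joins C2 of the naphthalene to the ester-bearing alkene carbon and can only give the ortho isomer 4, whose hydroxyl then closes the five-membered aryl lactone 5 with loss of MeOH. In the hot amine the acidic C3–H of 5 should move the double bond into conjugation to give 6; its E/Z ratio is immaterial because step 5 passes through the dienolate.

Step 3
Reactants: 1 8-methoxynaphthalen-1-ol
Product: 7 4-bromo-8-methoxynaphthalen-1-ol
Conditions: NBS (1.0 equiv), MeCN, −20 → 0 °C
Reagents that add atoms: N-bromosuccinimide, O=C1CCC(=O)N1Br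
Why: Electrophilic aromatic bromination: the free OH is the strongest donor of 1, so substitution should occur on the phenol ring and, at low temperature in MeCN, at the less hindered para carbon C4 and not on the anisole ring.

Step 4
Reactants: 7 4-bromo-8-methoxynaphthalen-1-ol
Product: 8 4-bromo-8-methoxy-1-(methoxymethoxy)naphthalene
Conditions: NaH, MOMCl, DMF, 0 °C → rt
Reagents that add atoms: chloromethyl methyl ether, COCCl
Why: O-Alkylation of the sodium naphtholate; the MOM acetal is stable to the amide bases and the palladium conditions ahead and is cleaved by mild acid that leaves the aryl methyl ethers alone.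

Step 5
Reactants: 6 (3E)-3-ethylidene-9-methoxynaphtho[1,2-b]furan-2(3H)-one; 8 4-bromo-8-methoxy-1-(methoxymethoxy)naphthalene
Product: 9 (3E)-9-methoxy-3-{2-[5-methoxy-4-(methoxymethoxy)naphthalen-1-yl]ethylidene}naphtho[1,2-b]furan-2(3H)-one
Conditions: LiN(SiMe3)2 (2.1 equiv), THF, −78 °C; then 8, Pd(dba)2 (5 mol %), P(t-Bu)3 (10 mol %), rt → 50 °C; AcOH, then Et3N (cat.)
Reagents that add atoms: none
Why: Palladium-catalysed γ-arylation (vinylogous α-arylation) of a preformed lithium dienolate: oxidative addition of 8 to zerovalent palladium, transmetallation by the dienolate of 6 and reductive elimination at the unhindered terminal carbon rather than at the fully substituted α-carbon, following the known arylation of ester enolates with Pd/P(t-Bu)3 and the γ-arylation of dienolates of unsaturated esters. Two equivalents of base keep the more acidic product as its dienolate; after the quench a trace of amine should give the conjugated lactone 9, whose alkene geometry (and any β,γ-unsaturated tautomer) is immaterial because step 6 converts it into dienolate 11.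

Step 6
Reactants: 9 (3E)-9-methoxy-3-{2-[5-methoxy-4-(methoxymethoxy)naphthalen-1-yl]ethylidene}naphtho[1,2-b]furan-2(3H)-one; 10 3-bromoanisole
Product: 14 2-(1-hydroxy-8-methoxynaphthalen-2-yl)-8-methoxy-4-[5-methoxy-4-(methoxymethoxy)naphthalen-1-yl]naphthalen-1-ol, via lithium dienolate 11 (not isolated), via 3-methoxybenzyne 12 (not isolated), via 4H-naphthalenone 13 (not isolated)
Conditions: LiTMP (lithium 2,2,6,6-tetramethylpiperidide, 3.5 equiv), THF, −78 °C; 10 (1.5 equiv), −78 °C → rt; AcOH
Reagents that add atoms: none
Why: The amide base removes a γ-hydrogen of 9 to give the lithium dienolate 11 (a 2-oxidonaphthofuran carrying the styryl group, held s-cis because the s-trans rotamer clashes with H-4 of the naphthofuran), and the same base lithiates 10 between OMe and Br so that loss of LiBr releases 3-methoxybenzyne 12. The γ-carbon of 11 (future C4 of unit B) adds to the aryne carbon remote from OMe, the more electrophilic terminus because the adjacent oxygen stabilises the carbanion that develops next to it; this aryl anion then attacks the lactone carbonyl (future C1) in a 6-exo-trig addition–elimination that expels the naphtholate oxygen of unit A. The two new bonds C4–C4a and C1–C8a close the phenol ring of unit B in a formal (4+2) annulation, concerted-asynchronous or stepwise, and the 4H-naphthalen-1-one 13 so formed is deprotonated at its doubly benzylic C4–H and aromatises to the bis-naphtholate of 14. The closest known reaction type is the annulation of arynes with lithium dienolates of α,β-unsaturated esters and amides to give 1-naphthols, which with 3-methoxybenzyne delivers the 8-methoxy-1-naphthol pattern needed here. No stereocentre survives (C4 of 13 is transient), so only regiochemistry matters: the orientation on the aryne is set by the OMe group as described, and reaction through the γ-carbon rather than the α-carbon is favoured because the α-carbon is fully substituted, α-attack would leave the aryl anion only a strained four-membered closure, and dienolates of 3-alkylidene oxindoles and benzofuranones are known to react as vinylogous (γ) donors. The lithium naphtholates formed are poor nucleophiles in THF at low temperature, which should limit further arylation by excess aryne, and the MOM ether and the methoxy groups are inert to the amide base.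

Step 7
Reactants: 14 2-(1-hydroxy-8-methoxynaphthalen-2-yl)-8-methoxy-4-[5-methoxy-4-(methoxymethoxy)naphthalen-1-yl]naphthalen-1-ol
Product: 15 2-(1-hydroxy-8-methoxynaphthalen-2-yl)-4-(4-hydroxy-5-methoxynaphthalen-1-yl)-8-methoxynaphthalen-1-ol
Conditions: HCl (3 M aq.), MeOH–THF, 40 °C
Reagents that add atoms: none
Why: Acid-catalysed acetal exchange transfers the methoxymethyl group to methanol; the aryl methyl ethers and the biaryl bonds are stable to these conditions, and the product has no stereocentre to disturb.

## Compound list

1 | 8-methoxynaphthalen-1-ol | COc1cccc2cccc(O)c12 | starting material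
2 | methyl (E)-4-bromobut-2-enoate | COC(=O)/C=C/CBr | starting material
3 | methyl (E)-4-[(8-methoxynaphthalen-1-yl)oxy]but-2-enoate | COC(=O)/C=C/COc1cccc2cccc(OC)c12 | intermediate
4 | methyl 2-(1-hydroxy-8-methoxynaphthalen-2-yl)but-3-enoate (racemic, not isolated) | COC(=O)C(C=C)c1ccc2cccc(OC)c2c1O | intermediate
5 | 3-ethenyl-9-methoxynaphtho[1,2-b]furan-2(3H)-one (racemic, not isolated) | O=C1Oc2c(ccc3cccc(OC)c23)C1C=C | intermediate
6 | (3E)-3-ethylidene-9-methoxynaphtho[1,2-b]furan-2(3H)-one (E drawn, Z equally usable) | O=C1Oc2c(ccc3cccc(OC)c23)/C1=C\C | intermediate
7 | 4-bromo-8-methoxynaphthalen-1-ol | COc1cccc2c(Br)ccc(O)c12 | intermediate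
8 | 4-bromo-8-methoxy-1-(methoxymethoxy)naphthalene | COCOc1ccc(Br)c2cccc(OC)c12 | intermediate
9 | (3E)-9-methoxy-3-{2-[5-methoxy-4-(methoxymethoxy)naphthalen-1-yl]ethylidene}naphtho[1,2-b]furan-2(3H)-one (E drawn, Z equally usable) | O=C1Oc2c(ccc3cccc(OC)c23)/C1=C\Cc1ccc(OCOC)c2c(OC)cccc12 | intermediate
10 | 3-bromoanisole | COc1cccc(Br)c1 | starting material
11 | lithium 9-methoxy-3-{(E)-2-[5-methoxy-4-(methoxymethoxy)naphthalen-1-yl]ethenyl}naphtho[1,2-b]furan-2-olate (not isolated) | [Li+].[O-]c1oc2c(ccc3cccc(OC)c23)c1/C=C/c1ccc(OCOC)c2c(OC)cccc12 | intermediate
12 | 3-methoxybenzyne (1-methoxy-2,3-didehydrobenzene, not isolated) | COC1=CC=CC#C1 | intermediate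
13 | 2-(1-hydroxy-8-methoxynaphthalen-2-yl)-8-methoxy-4-[5-methoxy-4-(methoxymethoxy)naphthalen-1-yl]naphthalen-1(4H)-one (racemic, not isolated) | COc1cccc2c1C(=O)C(c1ccc3cccc(OC)c3c1O)=CC2c1ccc(OCOC)c2c(OC)cccc12 | intermediate
14 | 2-(1-hydroxy-8-methoxynaphthalen-2-yl)-8-methoxy-4-[5-methoxy-4-(methoxymethoxy)naphthalen-1-yl]naphthalen-1-ol | COCOc1ccc(-c2cc(-c3ccc4cccc(OC)c4c3O)c(O)c3c(OC)cccc23)c2cccc(OC)c12 | intermediate
15 | 2-(1-hydroxy-8-methoxynaphthalen-2-yl)-4-(4-hydroxy-5-methoxynaphthalen-1-yl)-8-methoxynaphthalen-1-ol | COc1cccc2ccc(-c3cc(-c4ccc(O)c5c(OC)cccc45)c4cccc(OC)c4c3O)c(O)c12 | target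

## Step count and least certain steps

Total step count: 7. Longest linear sequence: 5 steps (1 → 3 → 6 → 9 → 14 → 15; the branch 1 → 7 → 8 joins at step 5).

**Step 6 (key step).** Three things may go wrong.
- The aryne may be attacked by the α-carbon of dienolate 11 instead of the γ-carbon. That would end in simple α-arylation or, after four-membered closure and ring opening, in the constitutional isomer with the two outer units exchanged.
- The product naphtholates may be arylated further by excess aryne.
- The aryne may be consumed by the amide base.

Fallback by cross-coupling, setting out from 8, 7 and 1 and returning at 15: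
- Miyaura borylation of 8 (B2pin2, Pd(dppf)Cl2, KOAc, dioxane, 90 °C) gives 2-[5-methoxy-4-(methoxymethoxy)naphthalen-1-yl]-4,4,5,5-tetramethyl-1,3,2-dioxaborolane F1.
- Suzuki–Miyaura coupling of F1 with 7 (Pd(OAc)2/SPhos, K3PO4, toluene–water) gives 8-methoxy-4-[5-methoxy-4-(methoxymethoxy)naphthalen-1-yl]naphthalen-1-ol F2.
- Bromination of F2 (NBS, cat. i-Pr2NH, CH2Cl2, 0 °C) can only go ortho because the para position is blocked, and gives 2-bromo-8-methoxy-4-[5-methoxy-4-(methoxymethoxy)naphthalen-1-yl]naphthalen-1-ol F3.
- In parallel 1 is converted (NaH, MOMCl) into 8-methoxy-1-(methoxymethoxy)naphthalene F4. Directed ortho-lithiation (n-BuLi, TMEDA, THF; B(OMe)3; aqueous acid) then gives [8-methoxy-1-(methoxymethoxy)naphthalen-2-yl]boronic acid F5.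
- Suzuki–Miyaura coupling of F3 with F5 gives 8-methoxy-2-[8-methoxy-1-(methoxymethoxy)naphthalen-2-yl]-4-[5-methoxy-4-(methoxymethoxy)naphthalen-1-yl]naphthalen-1-ol F6.
- HCl in MeOH removes both acetals and gives 15.

**Step 5.** Reductive elimination may occur at the α-carbon (quaternary centre) instead of the γ-carbon, the more acidic product may be arylated a second time, and 6 may self-condense by vinylogous Michael addition if deprotonation is incomplete.

Fallback without base in the coupling event, setting out from 8 and 6 and returning at 11:
- Vinylation of 8 (potassium vinyltrifluoroborate, Pd(dppf)Cl2, Cs2CO3, THF–water, 80 °C) gives 1-ethenyl-5-methoxy-4-(methoxymethoxy)naphthalene F7.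
- Kinetic deconjugation of 6 (LiN(SiMe3)2, THF, −78 °C, then AcOH) gives the vinyl lactone 5.
- Olefin cross-metathesis of 5 with F7 (second-generation Hoveyda–Grubbs catalyst, CH2Cl2, 40 °C) gives 9-methoxy-3-{(E)-2-[5-methoxy-4-(methoxymethoxy)naphthalen-1-yl]ethenyl}naphtho[1,2-b]furan-2(3H)-one F8.
- Under the conditions of step 6, F8 is deprotonated to the same dienolate 11.

**Step 2.** The [3,3] shift may be slow because the migrating terminus is an acrylate carbon, so thermal cleavage of the allyl ether can compete. Addition of the freed hydroxyl to the vinyl group (dihydrofuran formation) can also compete with lactonisation.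

Fallback, setting out from 1 and returning at 6:
- The titanium naphtholate of 1 (TiCl4, CH2Cl2, −78 → 0 °C) is hydroxyalkylated by ethyl 2-oxobutanoate. The chelated transition state delivers the keto ester to the ortho carbon only, and the adduct lactonises in the flask to 3-ethyl-3-hydroxy-9-methoxynaphtho[1,2-b]furan-2(3H)-one F9.
- Dehydration of F9 (TsOH cat., toluene, reflux, water removed) gives 6.

**Step 3.** Bromination may occur at C2 as well as at C4, and over-bromination may follow, because both positions of the phenol ring are activated.

Fallback that makes the ortho/para ratio irrelevant, setting out from 1 and returning at 8: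
- Exhaustive bromination of 1 (NBS, 2.1 equiv, MeCN) gives 2,4-dibromo-8-methoxynaphthalen-1-ol F10.
- Protection (NaH, MOMCl) gives 2,4-dibromo-8-methoxy-1-(methoxymethoxy)naphthalene F11.
- Bromine–lithium exchange with n-BuLi (1.0 equiv, THF, −78 °C) is directed by the acetal oxygens to the ortho bromine; a MeOH quench gives 8.

## Further compounds

F1 | step 6 | 2-[5-methoxy-4-(methoxymethoxy)naphthalen-1-yl]-4,4,5,5-tetramethyl-1,3,2-dioxaborolane | COCOc1ccc(B2OC(C)(C)C(C)(C)O2)c2cccc(OC)c12
F2 | step 6 | 8-methoxy-4-[5-methoxy-4-(methoxymethoxy)naphthalen-1-yl]naphthalen-1-ol | COCOc1ccc(-c2ccc(O)c3c(OC)cccc23)c2cccc(OC)c12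
F3 | step 6 | 2-bromo-8-methoxy-4-[5-methoxy-4-(methoxymethoxy)naphthalen-1-yl]naphthalen-1-ol | COCOc1ccc(-c2cc(Br)c(O)c3c(OC)cccc23)c2cccc(OC)c12
F4 | step 6 | 8-methoxy-1-(methoxymethoxy)naphthalene | COCOc1cccc2cccc(OC)c12
F5 | step 6 | [8-methoxy-1-(methoxymethoxy)naphthalen-2-yl]boronic acid | COCOc1c(B(O)O)ccc2cccc(OC)c12
F6 | step 6 | 8-methoxy-2-[8-methoxy-1-(methoxymethoxy)naphthalen-2-yl]-4-[5-methoxy-4-(methoxymethoxy)naphthalen-1-yl]naphthalen-1-ol | COCOc1ccc(-c2cc(-c3ccc4cccc(OC)c4c3OCOC)c(O)c3c(OC)cccc23)c2cccc(OC)c12
F7 | step 5 | 1-ethenyl-5-methoxy-4-(methoxymethoxy)naphthalene | C=Cc1ccc(OCOC)c2c(OC)cccc12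
F8 | step 5 | 9-methoxy-3-{(E)-2-[5-methoxy-4-(methoxymethoxy)naphthalen-1-yl]ethenyl}naphtho[1,2-b]furan-2(3H)-one (racemic) | O=C1Oc2c(ccc3cccc(OC)c23)C1/C=C/c1ccc(OCOC)c2c(OC)cccc12
F9 | step 2 | 3-ethyl-3-hydroxy-9-methoxynaphtho[1,2-b]furan-2(3H)-one (racemic) | CCC1(O)C(=O)Oc2c1ccc1cccc(OC)c21
F10 | step 3 | 2,4-dibromo-8-methoxynaphthalen-1-ol | COc1cccc2c(Br)cc(Br)c(O)c12
F11 | step 3 | 2,4-dibromo-8-methoxy-1-(methoxymethoxy)naphthalene | COCOc1c(Br)cc(Br)c2cccc(OC)c12
A1 | alternative 1 | 1-(benzyloxy)-2,4-dibromo-8-methoxynaphthalene | COc1cccc2c(Br)cc(Br)c(OCc3ccccc3)c12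
A2 | alternative 1 | 2-[1-(benzyloxy)-8-methoxynaphthalen-2-yl]-4,4,5,5-tetramethyl-1,3,2-dioxaborolane | COc1cccc2ccc(B3OC(C)(C)C(C)(C)O3)c(OCc3ccccc3)c12
A3 | alternative 1 | [4-(benzyloxy)-5-methoxynaphthalen-1-yl]boronic acid | COc1cccc2c(B(O)O)ccc(OCc3ccccc3)c12
A4 | alternative 2 | 4-(4-hydroxy-5-methoxynaphthalen-1-yl)-8-methoxynaphthalen-1-ol | COc1cccc2c(-c3ccc(O)c4c(OC)cccc34)ccc(O)c12
A5 | alternative 3 | di-tert-butyl[(2-bromo-8-methoxynaphthalen-1-yl)oxy]{[8-methoxy-4-(5-methoxy-4-(methoxymethoxy)naphthalen-1-yl)naphthalen-1-yl]oxy}silane | COCOc1ccc(-c2ccc(O[Si](Oc3c(Br)ccc4cccc(OC)c34)(C(C)(C)C)C(C)(C)C)c3c(OC)cccc23)c2cccc(OC)c12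
A6 | alternative 3 | seven-membered di-tert-butyl dioxasilepine bridging O1 of unit A and O1 of unit B, with the 2,2′ bond closed | COCOc1ccc(-c2cc3-c4ccc5cccc(OC)c5c4O[Si](C(C)(C)C)(C(C)(C)C)Oc3c3c(OC)cccc23)c2cccc(OC)c12
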